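A direct plan would buy both benzene rings and close the pyranone last. Acetophenone A1 would be brominated at its one free ring position to give bromoacetophenone A2, and the bromide of A2 would be exchanged for methoxide under copper catalysis to give tetramethoxyacetophenone A3. A3 would be condensed with O-benzylisovanillin A4 to chalcone A5, A5 would be cyclised oxidatively (I2/DMSO) to the pentaalkoxyflavone A6, and a boron Lewis acid would finally cleave the 5-O-methyl and 3'-O-benzyl ethers of A6.
Its weakest steps would be:
- **Bromination then copper methoxylation:** two steps, one a hot Ullmann-type exchange on a hindered ortho-bromophenol, to add a single methoxy group and no skeleton.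
- **The final double ether cleavage:** it would have to pick one of five methyl ethers on the most precious material, relying only on chelation, with over-demethylation at C6 or C4' the usual failure.
- **Methylating O5 only to demethylate it:** ring A is never built with its oxygens differentiated; the pattern is corrected at the end.

**Plan of the new route.** The retrosynthesis cuts ring A out of the target at C4a–C5 (6π electrocyclisation) and C8–C8a (carbonyl addition). The enabling feature is that C5–C8 of ring A form a 2,3-dimethoxy-1,4-dioxygenated four-carbon unit, which is dimethyl squarate. C4a=C8a is the C5=C6 enol-ether edge of a 2-aryl-4H-pyran-4-one, whose C6–H (α to the ring oxygen) is the acidic one, and O5 lies peri to C4=O. The rings arise in the order B (bought), C (pyranone, step 3), A (last, step 6). O8 is methylated at the alkoxide stage and O5 is born free from a ketene carbonyl, so no halogenation/methoxylation and no selective demethylation occur. The flavone nucleus first exists in the target itself, and the last step uses no reagent.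

Key step: step 6

Remark on the chemistry: the target has no stereocentre, so "single enantiomer" requires no stereocontrol. The quaternary carbon of 11/12 and C4a of 14 are racemic and are erased on aromatisation. Compounds 1, 4 and 8 are taken as catalogue items.

Step 1
Reactants: 1, isovanillic acid (3-hydroxy-4-methoxybenzoic acid)
Product: 2 tert-butyldimethylsilyl 3-(tert-butyldimethylsilyloxy)-4-methoxybenzoate
Conditions: TBSCl (2.3 equiv), imidazole (5 equiv), DMF, rt
Reagents that add atoms: tert-butyldimethylsilyl chloride, CC(C)(C)[Si](C)(C)Cl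
Why: Imidazole-mediated O-silylation of both the phenol and the acid should give an aryl silyl ether that survives the later basic steps and a silyl ester that is the direct precursor of the acid chloride under neutral conditions.

Step 2
Reactants: 2, the bis-silyl compound
Product: 3 3-(tert-butyldimethylsilyloxy)-4-methoxybenzoyl chloride
Conditions: (COCl)2 (1.2 equiv), DMF (cat.), CH2Cl2, 0 °C → rt; volatiles removed in vacuo
Reagents that add atoms: oxalyl chloride, O=C(Cl)C(=O)Cl
Why: Vilsmeier-type activation: the chloroiminium salt should convert the silyl ester directly into the acid chloride with loss of TBSCl, CO and CO2 and without HCl, so the aryl silyl ether is not touched.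

Step 3
Reactants: 3, the acid chloride; 4, (E)-4-methoxybut-3-en-2-one
Product: 7 2-[3-(tert-butyldimethylsilyloxy)-4-methoxyphenyl]-4H-pyran-4-one, via lithium dienolate 5 (not isolated), via enol-ether diketone 6 (not isolated)
Conditions: 4 (2.1 equiv), LiHMDS (2.1 equiv), THF, −78 °C; 3 (1 equiv), −78 °C; aq. NH4Cl; crude 6, TFA (0.2 equiv), toluene, rt
Reagents that add atoms: none
Why: C-acylation of the kinetic lithium dienolate of the vinylogous ester by the aroyl chloride (the second equivalent of enolate takes up the acidic diketone proton), followed by acid-catalysed 6-endo addition–elimination of the aryl-ketone enol oxygen onto the β-methoxy enone with loss of methanol, is the established two-stage γ-pyranone synthesis, and the aryl silyl ether should tolerate catalytic TFA in an aprotic solvent.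

Step 4
Reactants: 7, the 2-aryl-4H-pyran-4-one; 8, dimethyl squarate (3,4-dimethoxycyclobut-3-ene-1,2-dione)
Product: 11 4-{6-[3-(tert-butyldimethylsilyloxy)-4-methoxyphenyl]-4-oxo-4H-pyran-2-yl}-2,3,4-trimethoxycyclobut-2-en-1-one (racemic), via 6-lithiopyranone 9 (not isolated), via lithium alkoxide 10 (not isolated)
Conditions: LiTMP (1.05 equiv, from TMPH and n-BuLi), THF, −78 °C, 15 min; 8 (1.2 equiv), −78 °C; MeOTf (1.2 equiv), −78 → −20 °C; Et3N, then aq. NaHCO3
Reagents that add atoms: methyl trifluoromethanesulfonate, COS(=O)(=O)C(F)(F)F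
Why: Deprotonative lithiation with the hindered amide should remove the most acidic ring hydrogen of the γ-pyranone (C6–H, α to the ring oxygen and β to the carbonyl), the vinyllithium should add 1,2 to one of the two equivalent squarate carbonyls, and in-situ O-methylation of the tertiary lithium alkoxide (far more nucleophilic than the pyranone carbonyl oxygen, excess triflate being destroyed cold with triethylamine) marks the future O8 as a methyl ether before ring A exists; the new quaternary carbon is racemic and is erased in step 6.

Step 5
Reactants: 11, the silyl-protected trimethoxycyclobutenone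
Product: 12 4-[6-(3-hydroxy-4-methoxyphenyl)-4-oxo-4H-pyran-2-yl]-2,3,4-trimethoxycyclobut-2-en-1-one (racemic)
Conditions: TBAF (1.1 equiv), AcOH (1.2 equiv), THF, 0 °C
Reagents that add atoms: none
Why: Fluoride cleavage of an aryl silyl ether, buffered with acetic acid so that the phenoxide is protonated at once and cannot attack the vinylogous ester of the cyclobutenone, should leave the tertiary methyl ether and the enol ethers untouched.

Step 6
Reactants: 12, the phenolic trimethoxycyclobutenone
Product: 15 Gardenin D (5-hydroxy-2-(3-hydroxy-4-methoxyphenyl)-6,7,8-trimethoxy-4H-chromen-4-one), via dienylketene 13 (not isolated), via cyclohexadienone 14 (not isolated)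
Conditions: toluene (0.01 M, degassed), 110 °C (p-xylene, 138 °C, if slow)
Reagents that add atoms: none
Why: Heating should open the cyclobutenone by conrotatory 4π electrocyclic ring opening in which the C4 methoxy donor rotates outward and so turns the pyranonyl group inward, cis to the ketene in (Z)-dienylketene 13. Ring A then closes by 6π electrocyclisation between the electrophilic ketene carbon and C5 of the pyranone (its nucleophilic α-carbon and the only carbon neighbour of the attachment point, so there is no regiochemical alternative), forming the C4a–C5 bond of dienone 14. Enolisation of 14, whose C4a–H lies between two carbonyls, aromatises ring A: the former ketene oxygen becomes the free 5-OH hydrogen-bonded to C4=O, the carbinol carbon methylated in step 4 becomes C8–OMe, and the two squarate enol-ether carbons become C6–OMe and C7–OMe. The closest known reaction type is the thermal ring expansion of 4-alkenyl- and 4-heteroaryl-4-alkoxycyclobutenones to hydroquinone monoethers (Moore–Liebeskind benzannulation). No stereocentre is created, and the racemic centres of 12 and 14 vanish on aromatisation. The step needs ring closure to outrun intermolecular capture of the ketene by the free phenol, which the pre-organised intramolecular 6π closure and high dilution should secure, while the 5-OH/8-OMe differentiation is already fixed by the order of events at the carbinol carbon.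

**Compound list**
1 | isovanillic acid (3-hydroxy-4-methoxybenzoic acid) | COc1ccc(C(=O)O)cc1O | starting material
2 | tert-butyldimethylsilyl 3-(tert-butyldimethylsilyloxy)-4-methoxybenzoate | COc1ccc(C(=O)O[Si](C)(C)C(C)(C)C)cc1O[Si](C)(C)C(C)(C)C | intermediate
3 | 3-(tert-butyldimethylsilyloxy)-4-methoxybenzoyl chloride | COc1ccc(C(Cl)=O)cc1O[Si](C)(C)C(C)(C)C | intermediate
4 | (E)-4-methoxybut-3-en-2-one | CO/C=C/C(C)=O | starting material
5 | lithium (E)-4-methoxybuta-1,3-dien-2-olate | [Li+].[O-]C(=C)/C=C/OC | intermediate
6 | (E)-1-[3-(tert-butyldimethylsilyloxy)-4-methoxyphenyl]-5-methoxypent-4-ene-1,3-dione | CO/C=C/C(=O)CC(=O)c1ccc(OC)c(O[Si](C)(C)C(C)(C)C)c1 | intermediate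
7 | 2-[3-(tert-butyldimethylsilyloxy)-4-methoxyphenyl]-4H-pyran-4-one | COc1ccc(-c2cc(=O)cco2)cc1O[Si](C)(C)C(C)(C)C | intermediate
8 | dimethyl squarate (3,4-dimethoxycyclobut-3-ene-1,2-dione) | COC1=C(OC)C(=O)C1=O | starting material
9 | {6-[3-(tert-butyldimethylsilyloxy)-4-methoxyphenyl]-4-oxo-4H-pyran-2-yl}lithium | [Li]c1cc(=O)cc(-c2ccc(OC)c(O[Si](C)(C)C(C)(C)C)c2)o1 | intermediate
10 | lithium 1-{6-[3-(tert-butyldimethylsilyloxy)-4-methoxyphenyl]-4-oxo-4H-pyran-2-yl}-2,3-dimethoxy-4-oxocyclobut-2-en-1-olate (racemic) | [Li+].[O-]C1(c2cc(=O)cc(-c3ccc(OC)c(O[Si](C)(C)C(C)(C)C)c3)o2)C(=O)C(OC)=C1OC | intermediate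
11 | 4-{6-[3-(tert-butyldimethylsilyloxy)-4-methoxyphenyl]-4-oxo-4H-pyran-2-yl}-2,3,4-trimethoxycyclobut-2-en-1-one (racemic) | COC1(c2cc(=O)cc(-c3ccc(OC)c(O[Si](C)(C)C(C)(C)C)c3)o2)C(=O)C(OC)=C1OC | intermediate
12 | 4-[6-(3-hydroxy-4-methoxyphenyl)-4-oxo-4H-pyran-2-yl]-2,3,4-trimethoxycyclobut-2-en-1-one (racemic) | COC1(c2cc(=O)cc(-c3ccc(OC)c(O)c3)o2)C(=O)C(OC)=C1OC | intermediate
13 | (3Z)-4-[6-(3-hydroxy-4-methoxyphenyl)-4-oxo-4H-pyran-2-yl]-2,3,4-trimethoxybuta-1,3-dien-1-one | O=C=C(OC)/C(OC)=C(/OC)c1cc(=O)cc(-c2ccc(OC)c(O)c2)o1 | intermediate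
14 | 2-(3-hydroxy-4-methoxyphenyl)-6,7,8-trimethoxy-4aH-chromene-4,5-dione (racemic at C4a) | O=C1C(OC)=C(OC)C(OC)=C2OC(-c3ccc(OC)c(O)c3)=CC(=O)C12 | intermediate
15 | Gardenin D | COc1ccc(-c2cc(=O)c3c(O)c(OC)c(OC)c(OC)c3o2)cc1O | target

Total step count: 6. Longest linear sequence: 6 (1 → 15); 4 and 8 enter as bought components.

**Steps most likely to fail**

Step 4. Metalation could take place at C3/C5 (followed by ring opening of the pyranone), the lithiated pyranone could add to unreacted 7, or the alkoxide methylation could be incomplete. The fallback sets out from 7 and replaces direct lithiation by halogen–metal exchange. Zincation with TMPZnCl·LiCl (THF, rt), which should tolerate the pyranone carbonyl, and iodolysis would give 2-[3-(tert-butyldimethylsilyloxy)-4-methoxyphenyl]-6-iodo-4H-pyran-4-one F1. Iodine–magnesium exchange (iPrMgCl·LiCl, THF, −78 °C) and addition to 8 would give, after NH4Cl, the 4-hydroxycyclobutenone F2. O-Methylation of F2 with MeI/Ag2O (K2CO3, MeCN) would return to the route at 11.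

Step 6. The ketene could be acylated by the free phenol of a second molecule in competition with ring closure. The fallback sets out from 11 and carries the phenol masked through the ring expansion. Heating 11 itself (toluene or p-xylene, 110–138 °C) would give the 3'-O-silyl flavone F3 by the same 4π/6π sequence with no nucleophile present, and buffered fluoride (TBAF/AcOH, THF, 0 °C) would then cleave the silyl ether to arrive at 15.

Step 3. The dienolate could be O-acylated or acylated twice, or the silyl ether could be lost during the acid cyclisation. The fallback sets out from 3 and builds the pyranone by cycloaddition instead of acylation. Reduction with LiAlH(OtBu)3 (THF, −78 °C) would give 3-(tert-butyldimethylsilyloxy)-4-methoxybenzaldehyde F4. Hetero-Diels–Alder reaction of F4 with Danishefsky's diene (ZnCl2 or BF3·OEt2, then TFA) would give the racemic 2-aryl-2,3-dihydro-4H-pyran-4-one F5. Dehydrogenation of F5 (DDQ, dioxane, reflux, as for flavanone → flavone) would return to the route at 7.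

Further compounds
F1 | step 4 | 2-[3-(tert-butyldimethylsilyloxy)-4-methoxyphenyl]-6-iodo-4H-pyran-4-one | COc1ccc(-c2cc(=O)cc(I)o2)cc1O[Si](C)(C)C(C)(C)C
F2 | step 4 | 4-{6-[3-(tert-butyldimethylsilyloxy)-4-methoxyphenyl]-4-oxo-4H-pyran-2-yl}-4-hydroxy-2,3-dimethoxycyclobut-2-en-1-one (racemic) | COC1=C(OC)C(O)(c2cc(=O)cc(-c3ccc(OC)c(O[Si](C)(C)C(C)(C)C)c3)o2)C1=O
F3 | step 6 | 2-[3-(tert-butyldimethylsilyloxy)-4-methoxyphenyl]-5-hydroxy-6,7,8-trimethoxy-4H-chromen-4-one | COc1ccc(-c2cc(=O)c3c(O)c(OC)c(OC)c(OC)c3o2)cc1O[Si](C)(C)C(C)(C)C
F4 | step 3 | 3-(tert-butyldimethylsilyloxy)-4-methoxybenzaldehyde | COc1ccc(C=O)cc1O[Si](C)(C)C(C)(C)C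
F5 | step 3 | 2-[3-(tert-butyldimethylsilyloxy)-4-methoxyphenyl]-2,3-dihydro-4H-pyran-4-one (racemic) | COc1ccc(C2CC(=O)C=CO2)cc1O[Si](C)(C)C(C)(C)C
A1 | direct plan | 1-(6-hydroxy-2,3,4-trimethoxyphenyl)ethanone | CC(=O)c1c(O)cc(OC)c(OC)c1OC
A2 | direct plan | 1-(3-bromo-2-hydroxy-4,5,6-trimethoxyphenyl)ethanone | CC(=O)c1c(O)c(Br)c(OC)c(OC)c1OC
A3 | direct plan | 1-(2-hydroxy-3,4,5,6-tetramethoxyphenyl)ethanone | CC(=O)c1c(O)c(OC)c(OC)c(OC)c1OC
A4 | direct plan | 3-(benzyloxy)-4-methoxybenzaldehyde (O-benzylisovanillin) | COc1ccc(C=O)cc1OCc1ccccc1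
A5 | direct plan | (E)-3-[3-(benzyloxy)-4-methoxyphenyl]-1-(2-hydroxy-3,4,5,6-tetramethoxyphenyl)prop-2-en-1-one | COc1ccc(/C=C/C(=O)c2c(O)c(OC)c(OC)c(OC)c2OC)cc1OCc1ccccc1
A6 | direct plan | 2-[3-(benzyloxy)-4-methoxyphenyl]-5,6,7,8-tetramethoxy-4H-chromen-4-one | COc1ccc(-c2cc(=O)c3c(OC)c(OC)c(OC)c(OC)c3o2)cc1OCc1ccccc1
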